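The numbers of this flask are those of an exercise; no experiment stands behind them.

The constants below say where one molecule goes, so follow it.

    open intermediate + capture agent → trapped intermediate (k1 = 86.8 /M/s)
    substrate → open intermediate (k2 = 0.247 /s)
    partner + open intermediate ⇌ product (K3 = 1800 /M, k3 = 4700 /M/s)

| setting | Sunday's | Tuesday's | Saturday's | Thursday's |
|---|---|---|---|---|
| substrate | 0.50 mM (fed, over 40.0 s) | 0.50 mM | 0.50 mM | 0.50 mM |
| partner | 0.900 mM | 0.900 mM (fed, over 40.0 s) | 0.900 mM | 0.900 mM |
| capture agent | 0.0500 mM | 0.0500 mM | 0.0500 mM | 0.0500 mM |
| time | 80 s | 80 s |  | 80 s |
| remark | all but substrate at the start; substrate goes in evenly over 40.0 s, the run ends at 80 s | a stirred flask in which partner is dosed at a steady rate over 40.0 s without added volume, worked up at 80 s | one stirred flow tank at steady state, fed with the mixture as stated, mean residence time 80 s | everything together in a closed stirred flask, run for 80 s |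

- the set-up with the highest amount of open intermediate at the outlet or at the end, in percent of the substrate put in ("none" if the first two lie within 2 percentage points) (Sunday's / Tuesday's / Saturday's / Thursday's / none)
- amount of open intermediate at the outlet or at the end, in percent of the substrate put in, Sunday's
- amount of open intermediate at the outlet or at the end, in percent of the substrate put in, Tuesday's
- amount of open intermediate at the outlet or at the end, in percent of the substrate put in, Saturday's
- amount of open intermediate at the outlet or at the end, in percent of the substrate put in, Thursday's

Substrate opens with a half-life of 2.8 s. In Thursday's flask, as charged, partner then takes the open intermediate with a forward half-life of 0.16 s, against 160 s for capture agent, so the molecule reaches product first. Product also falls back, and this to and fro is quick beside the run. So you can ask where step 3 balances, with free partner counted after what product holds: solving that balance from 1800 /M and the charges gives 46.7 %. Call this the open share: the chance that an opened molecule, not trapped, is found open rather than as product.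

Now turn the settings by hand. With the substrate charge held, more partner leaves a smaller open share. The capture agent charge can take 10.0 % of the substrate charge, and it falls pseudo-first-order, at 86.8 /M/s times the open intermediate. Over 80 s in Thursday's flask I reckon that traps 8.03 %, which leaves 43.0 % open. Feeding substrate over 40.0 s shortens the exposure by about half the feed, so I reckon Sunday's at 43.4 %. I put Tuesday's between 42.0 % and Thursday's figure. I reckon Saturday's tank leaves 4.82 % of the substrate unopened and traps 6.19 %, which gives 41.6 %. My top two lie 0.40 percentage points apart, against a margin of 2 points, so I say none.

The forecast also says none, with 43.1 % for Sunday's, 42.2 % for Tuesday's, 41.1 % for Saturday's and 42.5 % for Thursday's, since “the top two set-ups still lie well within 2 points”. My Thursday's figure stands above its value, and so does my Saturday's.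

The run gives 43.1 % for Sunday's, 42.2 % for Tuesday's, 41.0 % for Saturday's and 42.5 % for Thursday's, so the answer is none; the top two stand 0.60 points apart, and a gap of 2 points would turn it. In Sunday's flask substrate opened during the feed, with 90 % of that turnover done by 40.0 s. From then to 80.0 s capture went on, trapped intermediate rising from 2.61 % to 6.53 % of the charge. Thursday's open share of 46.7 %, balanced again for the substrate left after its trapped 7.65 %, gives 42.5 % of the charge open, and that flask ended at 42.5 %. With 2.2 mM of partner in Sunday's flask, the same balance for the substrate left after its trapped 4.20 % gives 22.3 % of the charge open, and that flask ended at 22.3 %.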